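**Retrosynthetic overview**
1. The target comes from the bicyclic 3‑methoxy‑2‑ene‑4,8‑dione by Luche reduction of C4=O and desilylation; the C3–OMe enol ether is made from the saturated 4‑ketone by enolate hydroxylation, oxidation and diosphenol O‑methylation.
2. The six‑membered ring (C1–C2–C3–C4–C5–C8) is formed last, by intramolecular aldol C5→C4 of a 2‑(3‑oxopropyl)‑5‑methoxycyclopentanone.
3. Key C1–C2 bond (quaternary C1): intermolecular Mukaiyama–Michael addition of a regiodefined cyclopentanone enol silane to acrolein, anti to the C7 methyl.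
4. The cyclopentanone (formed first) is built by two anti‑selective Cu‑mediated 1,4‑additions to (S)‑2‑allyl‑4‑silyloxycyclopentenone: methyl first, then aryl after β‑elimination of the relay silyloxy group; C5–OMe by Rubottom oxidation and methylation.
5. (S)‑2‑Allyl‑4‑hydroxycyclopentenone comes from furfural and allyl Grignard by Piancatelli rearrangement and lipase resolution.

Convention: Ar = 3‑methoxy‑4‑(triisopropylsilyloxy)phenyl; bicyclic compounds 21–28 carry the target's numbering (C1 allyl‑bearing bridgehead, C8 bridging carbonyl), not lowest‑locant numbering.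

**Route**

Step 1
Reactants: 1 furfural; 2 allylmagnesium bromide
Product: 3 rac‑1‑(furan‑2‑yl)but‑3‑en‑1‑ol
Conditions: THF, −78 → 0 °C; then H2O
Reagents that add atoms: none
Why: Grignard carbonyl allylation (1,2‑addition) installs the future C1 allyl group; the carbinol stereocentre is destroyed in step 2, so the racemate is used.

Step 2
Reactants: 3 rac‑1‑(furan‑2‑yl)but‑3‑en‑1‑ol
Product: 5 rac‑2‑allyl‑4‑hydroxycyclopent‑2‑en‑1‑one, via rac‑trans‑5‑allyl‑4‑hydroxycyclopent‑2‑en‑1‑one 4 (not isolated)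
Conditions: ZnCl2 (cat.), dioxane/H2O, pH ≈ 6, reflux; then basic Al2O3, CH2Cl2, rt
Reagents that add atoms: water – O
Why: Piancatelli rearrangement (acid‑promoted furylcarbinol opening and conrotatory 4π electrocyclisation to the trans 4‑hydroxy‑5‑allyl enone), then the standard base‑mediated isomerisation to the more stable 2‑substituted 4‑hydroxycyclopentenone.

Step 3
Reactants: 5 rac‑2‑allyl‑4‑hydroxycyclopent‑2‑en‑1‑one
Product: 6 (S)‑2‑allyl‑4‑hydroxycyclopent‑2‑en‑1‑one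
Conditions: Amano lipase PS, vinyl acetate, MTBE, 30 °C, to ca. 55 % conversion; chromatography
Reagents that add atoms: none
Why: Lipase kinetic resolution (enantioselective transesterification): the (R)‑alcohol is expected to be acetylated faster, as in the resolution of the closely related pyrethroid alcohols, so the unreacted (S)‑alcohol is recovered in high ee; this centre relays all later stereocentres.

Step 4
Reactants: 6 (S)‑2‑allyl‑4‑hydroxycyclopent‑2‑en‑1‑one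
Product: 7 (S)‑2‑allyl‑4‑(tert‑butyldimethylsilyloxy)cyclopent‑2‑en‑1‑one
Conditions: TBSCl, imidazole, DMF, 0 °C → rt
Reagents that add atoms: tert‑butyldimethylsilyl chloride – CC(C)(C)[Si](C)(C)Cl
Why: Silyl ether formation gives the bulky C4 group that directs the next addition and later serves as leaving group.

Step 5
Reactants: 7 (S)‑2‑allyl‑4‑(tert‑butyldimethylsilyloxy)cyclopent‑2‑en‑1‑one
Product: 8 (3S,4S)‑2‑allyl‑4‑(tert‑butyldimethylsilyloxy)‑3‑methyl‑1‑(trimethylsilyloxy)cyclopent‑1‑ene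
Conditions: MeMgBr, CuBr·SMe2 (10 mol %), TMSCl, DMPU, THF, −78 °C; Et3N/pentane work‑up
Reagents that add atoms: methylmagnesium bromide – C[Mg]Br; chlorotrimethylsilane – C[Si](C)(C)Cl
Why: Cu‑catalysed conjugate addition occurs anti to the C4 silyloxy group (as in two‑component prostaglandin couplings) and sets the methyl stereocentre, while TMSCl traps the allyl‑bearing enolate regiospecifically before it can equilibrate.

Step 6
Reactants: 8 (3S,4S)‑enol silane; 9 acrolein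
Product: 10 (2R,3S,4S)‑2‑allyl‑4‑(tert‑butyldimethylsilyloxy)‑3‑methyl‑2‑(3‑oxopropyl)cyclopentan‑1‑one
Conditions: BF3·OEt2 (1 equiv), i‑PrOH (1 equiv), CH2Cl2, −78 °C
Reagents that add atoms: none
Why: Mukaiyama–Michael addition: the tetrasubstituted enol silane attacks Lewis‑acid‑activated acrolein on the face anti to the adjacent methyl, creating the quaternary carbon (future C1) with the oxopropyl chain trans and the allyl cis to methyl.

Step 7
Reactants: 10 keto aldehyde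
Product: 11 (2R,3S,4S)‑2‑allyl‑4‑(tert‑butyldimethylsilyloxy)‑2‑[2‑(1,3‑dioxolan‑2‑yl)ethyl]‑3‑methylcyclopentan‑1‑one
Conditions: TMSOCH2CH2OTMS, TMSOTf (cat.), CH2Cl2, −78 °C
Reagents that add atoms: 1,2‑bis(trimethylsilyloxy)ethane – C[Si](C)(C)OCCO[Si](C)(C)C
Why: Noyori acetalisation is selective for the aldehyde over the hindered ketone and masks it before base and Grignard chemistry (otherwise the C5 methylene would undergo a premature aldol).

Step 8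
Reactants: 11 keto acetal
Product: 12 (4R,5R)‑5‑allyl‑5‑[2‑(1,3‑dioxolan‑2‑yl)ethyl]‑4‑methylcyclopent‑2‑en‑1‑one
Conditions: DBU, CH2Cl2, 0 °C → rt
Reagents that add atoms: none
Why: E1cB β‑elimination of silanolate from the only enolisable α‑carbon gives the enone and moves the acceptor site to the carbon that must carry the aryl group; the methyl and quaternary centres are untouched.

Step 9
Reactants: 13 4‑bromo‑2‑methoxyphenol
Product: 14 (4‑bromo‑2‑methoxyphenoxy)triisopropylsilane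
Conditions: TIPSCl, imidazole, DMF, rt
Reagents that add atoms: triisopropylsilyl chloride – CC(C)[Si](Cl)(C(C)C)C(C)C
Why: Silylation gives a phenol protecting group that survives Grignard, acid and non‑nucleophilic base steps and can be removed at the end without hydrogenation or strong acid.

Step 10
Reactants: 12 enone; 14 aryl bromide
Product: 16 (3R,4R,5R)‑5‑allyl‑5‑[2‑(1,3‑dioxolan‑2‑yl)ethyl]‑3‑[3‑methoxy‑4‑(triisopropylsilyloxy)phenyl]‑4‑methyl‑1‑(trimethylsilyloxy)cyclopent‑1‑ene, via arylmagnesium bromide 15 (not isolated)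
Conditions: 14, Mg, THF, reflux; then CuBr·SMe2 (20 mol %), TMSCl, DMPU, 12, THF, −78 → −40 °C; Et3N work‑up
Reagents that add atoms: chlorotrimethylsilane – C[Si](C)(C)Cl; magnesium – [Mg] (ends in 15 only)
Why: Cu‑catalysed conjugate addition of the aryl Grignard occurs anti to the adjacent methyl, giving the trans aryl/methyl pair (future C6/C7), and TMSCl again delivers a single enol silane.

Step 11
Reactants: 16 enol silane
Product: 18 (2R,3R,4S,5S)‑2‑allyl‑2‑[2‑(1,3‑dioxolan‑2‑yl)ethyl]‑5‑hydroxy‑4‑[3‑methoxy‑4‑(triisopropylsilyloxy)phenyl]‑3‑methylcyclopentan‑1‑one, via 5‑trimethylsilyloxy ketone 17 (not isolated)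
Conditions: mCPBA (1.05 equiv), CH2Cl2, −20 → 0 °C; then aq. citric acid, THF, rt
Reagents that add atoms: 3‑chloroperbenzoic acid – O=C(OO)c1cccc(Cl)c1
Why: Rubottom oxidation: the electron‑rich enol silane is oxidised much faster than the terminal alkene, anti to the neighbouring aryl group; this centre is re‑enolised in step 14, so its configuration is not critical.

Step 12
Reactants: 18 α‑hydroxy ketone
Product: 19 (2R,3R,4S,5S)‑2‑allyl‑2‑[2‑(1,3‑dioxolan‑2‑yl)ethyl]‑5‑methoxy‑4‑[3‑methoxy‑4‑(triisopropylsilyloxy)phenyl]‑3‑methylcyclopentan‑1‑one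
Conditions: MeI, Ag2O, 4 Å MS, CH2Cl2, 40 °C, dark
Reagents that add atoms: iodomethane – CI
Why: Purdie O‑methylation under non‑basic conditions avoids enediol isomerisation of the α‑ketol.

Step 13
Reactants: 19 α‑methoxy ketone acetal
Product: 20 (2R,3R,4S,5S)‑2‑allyl‑5‑methoxy‑4‑[3‑methoxy‑4‑(triisopropylsilyloxy)phenyl]‑3‑methyl‑2‑(3‑oxopropyl)cyclopentan‑1‑one
Conditions: 1 M HCl, THF, rt
Reagents that add atoms: water – O
Why: Acid hydrolysis of the dioxolane releases the aldehyde; aryl TIPS ether, methyl ethers and the alkene are stable to dilute acid.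

Step 14
Reactants: 20 keto aldehyde
Product: 21 (1R,5R,6S,7R)‑1‑allyl‑4‑hydroxy‑5‑methoxy‑6‑[3‑methoxy‑4‑(triisopropylsilyloxy)phenyl]‑7‑methylbicyclo[3.2.1]octan‑8‑one (C4 epimers)
Conditions: DBU (0.5 equiv), CH2Cl2, rt
Reagents that add atoms: none
Why: Intramolecular aldol addition: the ketone can enolise only toward the methoxy‑bearing carbon and the tethered aldehyde can reach it only from its own face, so the C5 bridgehead forms with the required configuration; the carbinol epimers converge in step 15.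

Step 15
Reactants: 21 ketol
Product: 22 (1R,5R,6S,7R)‑1‑allyl‑5‑methoxy‑6‑[3‑methoxy‑4‑(triisopropylsilyloxy)phenyl]‑7‑methylbicyclo[3.2.1]octane‑4,8‑dione
Conditions: Dess–Martin periodinane, CH2Cl2, rt
Reagents that add atoms: none
Why: Dess–Martin oxidation of the hindered secondary alcohol locks the ring closure as a non‑enolisable 1,3‑dione.

Step 16
Reactants: 22 dione
Product: 23 (1S,5S,6S,7R)‑1‑allyl‑3‑hydroxy‑5‑methoxy‑6‑[3‑methoxy‑4‑(triisopropylsilyloxy)phenyl]‑7‑methylbicyclo[3.2.1]octane‑4,8‑dione (C3 epimers)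
Conditions: KHMDS, THF, −78 °C; 2‑(phenylsulfonyl)‑3‑phenyloxaziridine, −78 °C; AcOH quench
Reagents that add atoms: 2‑(phenylsulfonyl)‑3‑phenyloxaziridine – O=S(=O)(c1ccccc1)N1OC1c1ccccc1
Why: Davis enolate hydroxylation: C3 is the only enolisable position (C1 and C5 are bridgeheads), so the enolate forms regiospecifically.

Step 17
Reactants: 23 α‑hydroxy ketone
Product: 25 (1R,5S,6S,7R)‑1‑allyl‑3‑hydroxy‑5‑methoxy‑6‑[3‑methoxy‑4‑(triisopropylsilyloxy)phenyl]‑7‑methylbicyclo[3.2.1]oct‑2‑ene‑4,8‑dione, via 3,4,8‑trione 24 (not isolated)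
Conditions: Dess–Martin periodinane, CH2Cl2, rt
Reagents that add atoms: none
Why: Dess–Martin oxidation gives the 1,2‑dione, which can enolise only toward C2 and so tautomerises to a single diosphenol.

Step 18
Reactants: 25 diosphenol
Product: 26 (1R,5S,6S,7R)‑1‑allyl‑3,5‑dimethoxy‑6‑[3‑methoxy‑4‑(triisopropylsilyloxy)phenyl]‑7‑methylbicyclo[3.2.1]oct‑2‑ene‑4,8‑dione
Conditions: Me2SO4, K2CO3, acetone, rt
Reagents that add atoms: dimethyl sulfate – COS(=O)(=O)OC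
Why: O‑Methylation of the acidic diosphenol with a hard electrophile gives the 3‑methoxy enone; no other acidic OH is present.

Step 19
Reactants: 26 enedione
Product: 27 (1R,4S,5R,6S,7R)‑1‑allyl‑4‑hydroxy‑3,5‑dimethoxy‑6‑[3‑methoxy‑4‑(triisopropylsilyloxy)phenyl]‑7‑methylbicyclo[3.2.1]oct‑2‑en‑8‑one
Conditions: NaBH4, CeCl3·7H2O, MeOH, −78 °C
Reagents that add atoms: none
Why: Luche reduction should take the conjugated C4 ketone in preference to the C8 ketone flanked by two quaternary carbons, with hydride entering from the face opposite the C6–C7 bridge (shielded by the endo aryl) to give the (4S) alcohol.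

Step 20
Reactants: 27 silyl ether
Product: 28 (1R,4S,5R,6S,7R)‑1‑allyl‑4‑hydroxy‑6‑(4‑hydroxy‑3‑methoxyphenyl)‑3,5‑dimethoxy‑7‑methylbicyclo[3.2.1]oct‑2‑en‑8‑one
Conditions: TBAF, AcOH, THF, 0 °C
Reagents that add atoms: none
Why: Buffered fluoride desilylation frees the phenol without base‑induced retro‑aldol of the β‑hydroxy ketone or acid damage to the enol ether.

**Compound list**
1 | furfural | O=Cc1ccco1 | starting material
2 | allylmagnesium bromide | C=CC[Mg]Br | starting material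
3 | rac‑1‑(furan‑2‑yl)but‑3‑en‑1‑ol | C=CCC(O)c1ccco1 | intermediate
4 | rac‑trans‑5‑allyl‑4‑hydroxycyclopent‑2‑en‑1‑one (one enantiomer drawn) | O=C1C=C[C@@H](O)[C@@H]1CC=C | intermediate (not isolated)
5 | rac‑2‑allyl‑4‑hydroxycyclopent‑2‑en‑1‑one | C=CCC1=CC(O)CC1=O | intermediate
6 | (S)‑2‑allyl‑4‑hydroxycyclopent‑2‑en‑1‑one | C=CCC1=C[C@@H](O)CC1=O | intermediate
7 | (S)‑2‑allyl‑4‑(tert‑butyldimethylsilyloxy)cyclopent‑2‑en‑1‑one | C=CCC1=C[C@@H](O[Si](C)(C)C(C)(C)C)CC1=O | intermediate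
8 | (3S,4S)‑2‑allyl‑4‑(tert‑butyldimethylsilyloxy)‑3‑methyl‑1‑(trimethylsilyloxy)cyclopent‑1‑ene | C=CCC1=C(O[Si](C)(C)C)C[C@H](O[Si](C)(C)C(C)(C)C)[C@H]1C | intermediate
9 | acrolein | C=CC=O | starting material
10 | (2R,3S,4S)‑2‑allyl‑4‑(tert‑butyldimethylsilyloxy)‑3‑methyl‑2‑(3‑oxopropyl)cyclopentan‑1‑one | C=CC[C@@]1(CCC=O)C(=O)C[C@H](O[Si](C)(C)C(C)(C)C)[C@H]1C | intermediate
11 | (2R,3S,4S)‑2‑allyl‑4‑(tert‑butyldimethylsilyloxy)‑2‑[2‑(1,3‑dioxolan‑2‑yl)ethyl]‑3‑methylcyclopentan‑1‑one | C=CC[C@@]1(CCC2OCCO2)C(=O)C[C@H](O[Si](C)(C)C(C)(C)C)[C@H]1C | intermediate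
12 | (4R,5R)‑5‑allyl‑5‑[2‑(1,3‑dioxolan‑2‑yl)ethyl]‑4‑methylcyclopent‑2‑en‑1‑one | C=CC[C@@]1(CCC2OCCO2)C(=O)C=C[C@H]1C | intermediate
13 | 4‑bromo‑2‑methoxyphenol | COc1cc(Br)ccc1O | starting material
14 | (4‑bromo‑2‑methoxyphenoxy)triisopropylsilane | COc1cc(Br)ccc1O[Si](C(C)C)(C(C)C)C(C)C | intermediate
15 | [3‑methoxy‑4‑(triisopropylsilyloxy)phenyl]magnesium bromide | COc1cc([Mg]Br)ccc1O[Si](C(C)C)(C(C)C)C(C)C | intermediate (not isolated)
16 | (3R,4R,5R)‑5‑allyl‑5‑[2‑(1,3‑dioxolan‑2‑yl)ethyl]‑3‑Ar‑4‑methyl‑1‑(trimethylsilyloxy)cyclopent‑1‑ene | C=CC[C@@]1(CCC2OCCO2)C(O[Si](C)(C)C)=C[C@H](c2ccc(O[Si](C(C)C)(C(C)C)C(C)C)c(OC)c2)[C@H]1C | intermediate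
17 | (2R,3R,4S,5S)‑2‑allyl‑2‑[2‑(1,3‑dioxolan‑2‑yl)ethyl]‑4‑Ar‑3‑methyl‑5‑(trimethylsilyloxy)cyclopentan‑1‑one | C=CC[C@@]1(CCC2OCCO2)C(=O)[C@@H](O[Si](C)(C)C)[C@H](c2ccc(O[Si](C(C)C)(C(C)C)C(C)C)c(OC)c2)[C@H]1C | intermediate (not isolated)
18 | (2R,3R,4S,5S)‑2‑allyl‑2‑[2‑(1,3‑dioxolan‑2‑yl)ethyl]‑5‑hydroxy‑4‑Ar‑3‑methylcyclopentan‑1‑one | C=CC[C@@]1(CCC2OCCO2)C(=O)[C@@H](O)[C@H](c2ccc(O[Si](C(C)C)(C(C)C)C(C)C)c(OC)c2)[C@H]1C | intermediate
19 | (2R,3R,4S,5S)‑2‑allyl‑2‑[2‑(1,3‑dioxolan‑2‑yl)ethyl]‑5‑methoxy‑4‑Ar‑3‑methylcyclopentan‑1‑one | C=CC[C@@]1(CCC2OCCO2)C(=O)[C@@H](OC)[C@H](c2ccc(O[Si](C(C)C)(C(C)C)C(C)C)c(OC)c2)[C@H]1C | intermediate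
20 | (2R,3R,4S,5S)‑2‑allyl‑5‑methoxy‑4‑Ar‑3‑methyl‑2‑(3‑oxopropyl)cyclopentan‑1‑one | C=CC[C@@]1(CCC=O)C(=O)[C@@H](OC)[C@H](c2ccc(O[Si](C(C)C)(C(C)C)C(C)C)c(OC)c2)[C@H]1C | intermediate
21 | (1R,5R,6S,7R)‑1‑allyl‑4‑hydroxy‑5‑methoxy‑6‑Ar‑7‑methylbicyclo[3.2.1]octan‑8‑one (C4 epimers) | C=CC[C@@]12CCC(O)[C@@](OC)(C1=O)[C@H](c1ccc(O[Si](C(C)C)(C(C)C)C(C)C)c(OC)c1)[C@H]2C | intermediate
22 | (1R,5R,6S,7R)‑1‑allyl‑5‑methoxy‑6‑Ar‑7‑methylbicyclo[3.2.1]octane‑4,8‑dione | C=CC[C@@]12CCC(=O)[C@@](OC)(C1=O)[C@H](c1ccc(O[Si](C(C)C)(C(C)C)C(C)C)c(OC)c1)[C@H]2C | intermediate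
23 | (1S,5S,6S,7R)‑1‑allyl‑3‑hydroxy‑5‑methoxy‑6‑Ar‑7‑methylbicyclo[3.2.1]octane‑4,8‑dione (C3 epimers) | C=CC[C@@]12CC(O)C(=O)[C@@](OC)(C1=O)[C@H](c1ccc(O[Si](C(C)C)(C(C)C)C(C)C)c(OC)c1)[C@H]2C | intermediate
24 | (1S,5S,6S,7R)‑1‑allyl‑5‑methoxy‑6‑Ar‑7‑methylbicyclo[3.2.1]octane‑3,4,8‑trione | C=CC[C@@]12CC(=O)C(=O)[C@@](OC)(C1=O)[C@H](c1ccc(O[Si](C(C)C)(C(C)C)C(C)C)c(OC)c1)[C@H]2C | intermediate (not isolated)
25 | (1R,5S,6S,7R)‑1‑allyl‑3‑hydroxy‑5‑methoxy‑6‑Ar‑7‑methylbicyclo[3.2.1]oct‑2‑ene‑4,8‑dione | C=CC[C@@]12C=C(O)C(=O)[C@@](OC)(C1=O)[C@H](c1ccc(O[Si](C(C)C)(C(C)C)C(C)C)c(OC)c1)[C@H]2C | intermediate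
26 | (1R,5S,6S,7R)‑1‑allyl‑3,5‑dimethoxy‑6‑Ar‑7‑methylbicyclo[3.2.1]oct‑2‑ene‑4,8‑dione | C=CC[C@@]12C=C(OC)C(=O)[C@@](OC)(C1=O)[C@H](c1ccc(O[Si](C(C)C)(C(C)C)C(C)C)c(OC)c1)[C@H]2C | intermediate
27 | (1R,4S,5R,6S,7R)‑1‑allyl‑4‑hydroxy‑3,5‑dimethoxy‑6‑Ar‑7‑methylbicyclo[3.2.1]oct‑2‑en‑8‑one | C=CC[C@@]12C=C(OC)[C@H](O)[C@@](OC)(C1=O)[C@H](c1ccc(O[Si](C(C)C)(C(C)C)C(C)C)c(OC)c1)[C@H]2C | intermediate
28 | (1R,4S,5R,6S,7R)‑1‑allyl‑4‑hydroxy‑6‑(4‑hydroxy‑3‑methoxyphenyl)‑3,5‑dimethoxy‑7‑methylbicyclo[3.2.1]oct‑2‑en‑8‑one | C=CC[C@@]12C=C(OC)[C@H](O)[C@@](OC)(C1=O)[C@H](c1ccc(O)c(OC)c1)[C@H]2C | target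

**Summary**
Total steps: 20. Longest linear sequence: 19 steps (1–8 and 10–20, from furfural); the aryl branch adds step 9 before the union in step 10.

**Steps most likely to fail**

Step 6 (Mukaiyama–Michael to acrolein: 1,2‑addition, polymerisation or modest facial selectivity at the quaternary carbon). The fallback sets out from 8. MeLi (THF, 0 °C) releases the regiodefined lithium enolate F1, which is alkylated with propargyl bromide (DMPU, −78 → 0 °C), again anti to the methyl, to give (2S,3S,4S)‑2‑allyl‑4‑(tert‑butyldimethylsilyloxy)‑3‑methyl‑2‑(prop‑2‑yn‑1‑yl)cyclopentan‑1‑one F2. Ruthenium‑catalysed anti‑Markovnikov hydration of the terminal alkyne (Grotjahn‑type CpRu catalyst, aqueous acetone, 60 °C), which leaves the allyl group alone, then gives aldehyde 10, where the route is rejoined.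

Step 14 (aldol closure: congested bond cis to the aryl group, reversible, competing aldehyde self‑condensation). The fallback sets out from 20. Pinnick oxidation (NaClO2, NaH2PO4, 2‑methyl‑2‑butene) gives the carboxylic acid F3, and TMSCHN2 gives its methyl ester F4. LiHMDS (THF, −78 → −20 °C) forms the only possible ketone enolate (C5), which acylates intramolecularly in a kinetically controlled Claisen (Dieckmann‑type) condensation. This gives dione 22 directly, so steps 14 and 15 are bypassed and the route is rejoined at 22.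

Step 19 (chemoselectivity between the C4 enone carbonyl and the C8 ketone). The fallback sets out from 26. Both carbonyls are reduced (excess NaBH4, CeCl3, MeOH, 0 °C; the C4 hydride again enters anti to the C6–C7 bridge) to give the 4,8‑diol F5. The less hindered allylic C4–OH is silylated selectively (TESCl, imidazole, DMF, −20 °C) to give the 4‑O‑triethylsilyl ether F6. The hindered C8–OH is re‑oxidised with Dess–Martin periodinane to the 8‑ketone F7, and TBAF/AcOH removes both silyl groups to arrive at the target 28.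

**Further compounds**
F1 | step 6 | lithium (3S,4S)‑2‑allyl‑4‑(tert‑butyldimethylsilyloxy)‑3‑methylcyclopent‑1‑en‑1‑olate | C=CCC1=C(O[Li])C[C@H](O[Si](C)(C)C(C)(C)C)[C@H]1C
F2 | step 6 | (2S,3S,4S)‑2‑allyl‑4‑(tert‑butyldimethylsilyloxy)‑3‑methyl‑2‑(prop‑2‑yn‑1‑yl)cyclopentan‑1‑one | C=CC[C@@]1(CC#C)C(=O)C[C@H](O[Si](C)(C)C(C)(C)C)[C@H]1C
F3 | step 14 | 3‑[(1R,2R,3S,4S)‑1‑allyl‑4‑methoxy‑3‑[3‑methoxy‑4‑(triisopropylsilyloxy)phenyl]‑2‑methyl‑5‑oxocyclopentyl]propanoic acid | C=CC[C@@]1(CCC(=O)O)C(=O)[C@@H](OC)[C@H](c2ccc(O[Si](C(C)C)(C(C)C)C(C)C)c(OC)c2)[C@H]1C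
F4 | step 14 | methyl 3‑[(1R,2R,3S,4S)‑1‑allyl‑4‑methoxy‑3‑[3‑methoxy‑4‑(triisopropylsilyloxy)phenyl]‑2‑methyl‑5‑oxocyclopentyl]propanoate | C=CC[C@@]1(CCC(=O)OC)C(=O)[C@@H](OC)[C@H](c2ccc(O[Si](C(C)C)(C(C)C)C(C)C)c(OC)c2)[C@H]1C
F5 | step 19 | (1R,4S,5S,6S,7R)‑1‑allyl‑3,5‑dimethoxy‑6‑[3‑methoxy‑4‑(triisopropylsilyloxy)phenyl]‑7‑methylbicyclo[3.2.1]oct‑2‑ene‑4,8‑diol (C8 epimers) | C=CC[C@@]12C=C(OC)[C@H](O)[C@@](OC)(C1O)[C@H](c1ccc(O[Si](C(C)C)(C(C)C)C(C)C)c(OC)c1)[C@H]2C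
F6 | step 19 | (1R,4S,5S,6S,7R)‑1‑allyl‑3,5‑dimethoxy‑6‑[3‑methoxy‑4‑(triisopropylsilyloxy)phenyl]‑7‑methyl‑4‑(triethylsilyloxy)bicyclo[3.2.1]oct‑2‑en‑8‑ol (C8 epimers) | C=CC[C@@]12C=C(OC)[C@H](O[Si](CC)(CC)CC)[C@@](OC)(C1O)[C@H](c1ccc(O[Si](C(C)C)(C(C)C)C(C)C)c(OC)c1)[C@H]2C
F7 | step 19 | (1R,4S,5R,6S,7R)‑1‑allyl‑3,5‑dimethoxy‑6‑[3‑methoxy‑4‑(triisopropylsilyloxy)phenyl]‑7‑methyl‑4‑(triethylsilyloxy)bicyclo[3.2.1]oct‑2‑en‑8‑one | C=CC[C@@]12C=C(OC)[C@H](O[Si](CC)(CC)CC)[C@@](OC)(C1=O)[C@H](c1ccc(O[Si](C(C)C)(C(C)C)C(C)C)c(OC)c1)[C@H]2C
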